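**Plan**

- Retrosynthetic cuts, in order: the O6–vanilloyl ester bond, the two epoxide C–O bonds (back to the C4=C5 olefin), the ring bond C1–C2, the C10–CH3 and C1–I bonds, C8–C9, and C6–C7.
- Forward: the acyclic C2–C9 chain is built first (aldol for C6–C7, propargylation for C8–C9). Carboalumination–iodination then adds the C10 methyl and the C1 iodide. The only carbocycle, the ten-membered ring C1–C10, closes last at C1–C2, and the oxirane ring follows.
- Enabling feature: C1–C2 joins the sp2 carbon C1 of the E-trisubstituted C1=C10 olefin to the plain methylene C2 (next to C3H2). The ring can therefore be closed by alkenyl–alkyl coupling between a C1 vinyl iodide of preset geometry and a C2 borane made from a C2=C3 vinyl group.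
- Stereochemistry: C6 and C7 come from an Evans syn aldol with the (S)-4-benzyl auxiliary. C8 comes from chelate-controlled propargylation. C4 and C5 come from C6–OH-directed epoxidation of the exposed face of the ring olefin. Both E olefins are made in the open chain (E-enynol starting material, syn-carboalumination).

Key step: step 12

Assumption: germacrane numbering (ring C1–C10, methyls on C4 and C10, isopropyl on C7) is used for all intermediates, and 5 and 14 are taken as purchasable.

Remark: the spatial arrangement at C6, C7 and C8 is the same from 15 onward; the changes in R/S letters reflect CIP priorities only. Macrocycles 20 and 21 are 1,5-dienes and are to be kept at or below 40 °C to avoid Cope rearrangement.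

**Step 1**
Reactants: 1 isovaleryl chloride; 2 (S)-4-benzyl-2-oxazolidinone
Product: 4 (S)-4-benzyl-3-(3-methylbutanoyl)oxazolidin-2-one, via lithium oxazolidinide 3 (not isolated)
Conditions: n-BuLi, THF, −78 °C; then 1, −78 → 0 °C
Reagents that add atoms: none
Why: N-acylation of the lithiated oxazolidinone with an acid chloride is the standard loading of an Evans auxiliary and creates no stereocentre.

**Step 2**
Reactants: 5 (E)-3-methylpent-2-en-4-yn-1-ol
Product: 6 (E)-3-methylpenta-2,4-dien-1-ol
Conditions: H2 (1 atm), Pd/CaCO3 poisoned with Pb(OAc)2, quinoline, Et2O, 0 °C → rt, stopped after one equivalent of H2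
Reagents that add atoms: none
Why: Lindlar semi-hydrogenation reduces the terminal alkyne of the conjugated enyne to the vinyl group and stops there, so the E geometry of the future C4=C5 olefin is kept and the C2=C3 terminus is in place.

**Step 3**
Reactants: 6 (E)-3-methylpenta-2,4-dien-1-ol
Product: 7 (E)-3-methylpenta-2,4-dienal
Conditions: MnO2 (activated, excess), CH2Cl2, rt; filtered and dried solution used directly
Reagents that add atoms: none
Why: MnO2 oxidation of an allylic alcohol gives the volatile dienal selectively without isomerising the E olefin or touching the diene.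

**Step 4**
Reactants: 4 (S)-4-benzyl-3-(3-methylbutanoyl)oxazolidin-2-one; 7 (E)-3-methylpenta-2,4-dienal
Product: 9 (S)-4-benzyl-3-[(2S,3R,4E)-3-hydroxy-5-methyl-2-(propan-2-yl)hepta-4,6-dienoyl]oxazolidin-2-one, via dibutylboron Z-enolate 8 (not isolated)
Conditions: Bu2BOTf, Et3N, CH2Cl2, 0 °C; then 7 in CH2Cl2, −78 → 0 °C; pH 7 buffer, MeOH, 30% H2O2, 0 °C
Reagents that add atoms: none
Why: Evans syn aldol reaction in which the Z boron enolate reacts through a closed Zimmerman–Traxler chair with the auxiliary carbonyl turned away from boron, which should set C7 and C6 syn with the absolute sense required by the target.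

**Step 5**
Reactants: 9 the syn-aldol imide
Product: 10 (2R,3R,4E)-5-methyl-2-(propan-2-yl)hepta-4,6-diene-1,3-diol
Conditions: LiBH4, MeOH (1 equiv), THF, 0 °C
Reagents that add atoms: none
Why: Hydroxyl-assisted LiBH4 reduction cleaves the exocyclic acyl–nitrogen bond of the hindered imide (reductive auxiliary removal), returns the auxiliary and leaves C6 and C7 untouched.

**Step 6**
Reactants: 10 the 1,3-diol
Product: 11 (2S,4R,5R)-2-(4-methoxyphenyl)-4-[(1E)-2-methylbuta-1,3-dien-1-yl]-5-(propan-2-yl)-1,3-dioxane
Conditions: 4-MeOC6H4CH(OMe)2, PPTS (cat.), CH2Cl2, rt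
Reagents that add atoms: 4-methoxybenzaldehyde dimethyl acetal, COc1ccc(C(OC)OC)cc1
Why: Acid-catalysed transacetalisation closes the six-membered p-methoxybenzylidene acetal under thermodynamic control (aryl and dienyl groups equatorial, which fixes the acetal carbon), and the weak acid should not ionise the dienylic C6–O bond.

**Step 7**
Reactants: 11 the p-methoxybenzylidene acetal
Product: 12 (2R,3R,4E)-3-[(4-methoxybenzyl)oxy]-5-methyl-2-(propan-2-yl)hepta-4,6-dien-1-ol
Conditions: iBu2AlH (3 equiv), CH2Cl2, −78 → 0 °C; aqueous potassium sodium tartrate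
Reagents that add atoms: none
Why: Regioselective reductive acetal opening in which iBu2AlH binds the less hindered primary-side oxygen O8 and delivers hydride to the oxocarbenium ion, leaving the PMB ether on the secondary O6 and a free primary C8 alcohol.

**Step 8**
Reactants: 12 the C8 primary alcohol
Product: 13 (2S,3R,4E)-3-[(4-methoxybenzyl)oxy]-5-methyl-2-(propan-2-yl)hepta-4,6-dienal
Conditions: Dess–Martin periodinane, pyridine, CH2Cl2, 0 °C → rt; used at once
Reagents that add atoms: none
Why: Dess–Martin oxidation gives the C8 aldehyde under buffered conditions that should neither epimerise C7 nor affect the diene and the PMB ether.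

**Step 9**
Reactants: 13 the C8 aldehyde; 14 allenyltributylstannane
Product: 15 (3E,5R,6R,7R)-5-[(4-methoxybenzyl)oxy]-3-methyl-6-(propan-2-yl)deca-1,3-dien-9-yn-7-ol
Conditions: MgBr2·OEt2 (3 equiv), CH2Cl2, −20 °C; then 14, −78 → −20 °C
Reagents that add atoms: none
Why: Chelation-controlled SE2' propargylation in which MgBr2 ties the aldehyde oxygen and O6 into a six-membered chelate carrying the C7 isopropyl and the C6 dienyl group on the same face, so the stannane should add from the opposite face and give the 8R alcohol (7,8-anti and 6,8-anti).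

**Step 10**
Reactants: 15 the homopropargylic alcohol
Product: 16 (3E,5R,6S,7R)-7-[(tert-butyldimethylsilyl)oxy]-5-[(4-methoxybenzyl)oxy]-3-methyl-6-(propan-2-yl)deca-1,3-dien-9-yne
Conditions: TBSOTf, 2,6-lutidine, CH2Cl2, −78 → 0 °C
Reagents that add atoms: tert-butyldimethylsilyl triflate, CC(C)(C)[Si](C)(C)OS(=O)(=O)C(F)(F)F
Why: Silylation of a hindered secondary alcohol with the silyl triflate and a hindered pyridine base is standard and gives a C8 ether orthogonal to the C6 PMB ether.

**Step 11**
Reactants: 16 the silylated alkyne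
Product: 18 (3E,5R,6S,7R,9E)-7-[(tert-butyldimethylsilyl)oxy]-10-iodo-5-[(4-methoxybenzyl)oxy]-3,9-dimethyl-6-(propan-2-yl)deca-1,3,9-triene, via E-alkenyl(dimethyl)alane 17 (not isolated)
Conditions: Me3Al (3 equiv), Cp2ZrCl2 (0.2 equiv), H2O (1.5 equiv), CH2Cl2, −30 °C; then I2, THF, −30 → 0 °C
Reagents that add atoms: trimethylaluminium, C[Al](C)C; iodine, II
Why: Negishi zirconium-catalysed carboalumination adds methyl (to C10) and aluminium (to C1) syn across the terminal alkyne, which reacts far faster than the olefins at low temperature, and iodinolysis of the C–Al bond with retention gives the E vinyl iodide.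

**Step 12**
Reactants: 18 the acyclic E-vinyl iodide diene
Product: 20 (1(10)E,4E,6R,7S,8R)-8-[(tert-butyldimethylsilyl)oxy]-6-[(4-methoxybenzyl)oxy]germacra-1(10),4-diene, via B-alkyl-9-BBN adduct 19 (not isolated)
Conditions: 9-BBN (1.5 equiv), THF, 0 °C → rt; then syringe-pump addition over 10 h to PdCl2(dppf) (20 mol %), AsPh3 (20 mol %), Cs2CO3 (4 equiv), degassed DMF/THF/H2O, rt → 40 °C, final concentration about 1 mM
Reagents that add atoms: none
Why: Hydroboration with 9-BBN places boron on C2 of the monosubstituted C2=C3 vinyl group, the only olefin in 18 that this hindered borane attacks at room temperature (the two trisubstituted olefins, one of them the vinyl iodide, are far slower). Zerovalent palladium then inserts into the C1–I bond with retention, the base-activated borate transfers the C2 alkyl group to the alkenyl divalent palladium iodide, and reductive elimination forms C1–C2; this is an intramolecular B-alkyl Suzuki–Miyaura coupling, whose closest known use is the macrocyclisation of ω-boryl alkenyl iodides to twelve-membered and larger carbocycles. The ten-membered ring C1–C10 closes end to end through an eleven-membered alkyl(alkenyl)palladacycle that contracts on reductive elimination. No stereocentre is formed: C6, C7 and C8 are spectators and both olefin geometries are carried over because oxidative addition and reductive elimination retain configuration. The step needs cyclisation to outrun oligomerisation and β-hydride elimination, which is addressed by slow addition at high dilution, the wide-bite-angle dppf ligand with AsPh3, and a temperature low enough to keep the new 1,5-diene out of its Cope rearrangement range.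

**Step 13**
Reactants: 20 the protected germacradiene
Product: 21 (1(10)E,4E,6R,7S,8R)-8-[(tert-butyldimethylsilyl)oxy]germacra-1(10),4-dien-6-ol
Conditions: DDQ (1.2 equiv), CH2Cl2/pH 7 phosphate buffer, 0 °C
Reagents that add atoms: none
Why: Oxidative PMB cleavage by DDQ (hydride abstraction at the electron-rich benzylic position, then hydrolysis of the oxocarbenium ion) frees the allylic C6 hydroxyl while the silyl ether and both ring olefins should remain.

**Step 14**
Reactants: 21 the allylic alcohol
Product: 22 (1(10)E,4R,5R,6S,7S,8R)-8-[(tert-butyldimethylsilyl)oxy]-4,5-epoxygermacr-1(10)-en-6-ol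
Conditions: VO(acac)2 (10 mol %), t-BuOOH (1.5 equiv, decane solution), CH2Cl2, 0 °C → rt
Reagents that add atoms: tert-butyl hydroperoxide, CC(C)(C)OO
Why: Vanadium-catalysed hydroxyl-directed epoxidation in which the vanadate ester of O6 delivers oxygen only to the adjacent C4=C5 olefin (not to the remote C1=C10 olefin) on its outward face, where O6 sits when H6 eclipses the olefin to avoid allylic strain with the C4 methyl, and this face should give the 4R,5R epoxide.

**Step 15**
Reactants: 23 vanillic acid
Product: 25 4-[(tert-butyldimethylsilyl)oxy]-3-methoxybenzoic acid, via bis-silylated vanillate 24 (not isolated)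
Conditions: TBSCl (2.5 equiv), imidazole, DMF, rt; then AcOH/THF/H2O, rt
Reagents that add atoms: tert-butyldimethylsilyl chloride, CC(C)(C)[Si](C)(C)Cl
Why: Silylation of both acidic hydroxyls followed by selective hydrolysis of the much more labile silyl ester leaves the phenol masked as its TBS ether, which prevents self-acylation in the esterification.

**Step 16**
Reactants: 22 the epoxy alcohol; 25 4-[(tert-butyldimethylsilyl)oxy]-3-methoxybenzoic acid
Product: 27 (1(10)E,4R,5R,6S,7S,8R)-8-[(tert-butyldimethylsilyl)oxy]-4,5-epoxygermacr-1(10)-en-6-yl 4-[(tert-butyldimethylsilyl)oxy]-3-methoxybenzoate, via mixed Yamaguchi anhydride 26 (not isolated)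
Conditions: 25 (2 equiv), 2,4,6-Cl3C6H2COCl, Et3N, THF, rt; then 22, DMAP, toluene, rt → 40 °C
Reagents that add atoms: none
Why: Yamaguchi esterification in which DMAP attacks the unhindered vanilloyl carbonyl of the mixed anhydride and the acylpyridinium ion acylates the secondary C6 hydroxyl under basic conditions that leave the epoxide and all stereocentres unchanged.

**Step 17**
Reactants: 27 the bis-silylated ester
Product: 28 (1(10)E,4R,5R,6S,7R,8R)-4,5-epoxy-8-hydroxygermacr-1(10)-en-6-yl 4-hydroxy-3-methoxybenzoate
Conditions: Bu4NF (4 equiv), AcOH (4 equiv), THF, 0 °C → rt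
Reagents that add atoms: none
Why: Fluoride desilylation removes the aryl and the secondary alkyl silyl ether in one operation, and the acetic acid buffer keeps the medium too mild for acyl migration from O6 to O8 or for transannular opening of the epoxide.

**Compound list**

1 | isovaleryl chloride | CC(C)CC(Cl)=O | starting material
2 | (S)-4-benzyl-2-oxazolidinone | O=C1N[C@@H](Cc2ccccc2)CO1 | starting material
3 | N-lithio-(S)-4-benzyl-2-oxazolidinone (formed in the flask) | [Li]N1[C@@H](Cc2ccccc2)COC1=O | intermediate
4 | (S)-4-benzyl-3-(3-methylbutanoyl)oxazolidin-2-one | CC(C)CC(=O)N1[C@@H](Cc2ccccc2)COC1=O | intermediate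
5 | (E)-3-methylpent-2-en-4-yn-1-ol | OC/C=C(C)/C#C | starting material
6 | (E)-3-methylpenta-2,4-dien-1-ol | OC/C=C(C)/C=C | intermediate
7 | (E)-3-methylpenta-2,4-dienal | O=C/C=C(C)/C=C | intermediate
8 | dibutylboron (Z)-enolate of 4 (formed in the flask) | CCCCB(CCCC)O/C(=C\C(C)C)N1[C@@H](Cc2ccccc2)COC1=O | intermediate
9 | (S)-4-benzyl-3-[(2S,3R,4E)-3-hydroxy-5-methyl-2-(propan-2-yl)hepta-4,6-dienoyl]oxazolidin-2-one | O=C1OC[C@H](Cc2ccccc2)N1C(=O)[C@@H](C(C)C)[C@H](O)/C=C(C)/C=C | intermediate
10 | (2R,3R,4E)-5-methyl-2-(propan-2-yl)hepta-4,6-diene-1,3-diol | OC[C@@H](C(C)C)[C@H](O)/C=C(C)/C=C | intermediate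
11 | (2S,4R,5R)-2-(4-methoxyphenyl)-4-[(1E)-2-methylbuta-1,3-dien-1-yl]-5-(propan-2-yl)-1,3-dioxane | COc1ccc([C@H]2OC[C@@H](C(C)C)[C@@H](/C=C(C)/C=C)O2)cc1 | intermediate
12 | (2R,3R,4E)-3-[(4-methoxybenzyl)oxy]-5-methyl-2-(propan-2-yl)hepta-4,6-dien-1-ol | OC[C@@H](C(C)C)[C@H](OCc1ccc(OC)cc1)/C=C(C)/C=C | intermediate
13 | (2S,3R,4E)-3-[(4-methoxybenzyl)oxy]-5-methyl-2-(propan-2-yl)hepta-4,6-dienal | O=C[C@@H](C(C)C)[C@H](OCc1ccc(OC)cc1)/C=C(C)/C=C | intermediate
14 | allenyltributylstannane | C=C=C[Sn](CCCC)(CCCC)CCCC | starting material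
15 | (3E,5R,6R,7R)-5-[(4-methoxybenzyl)oxy]-3-methyl-6-(propan-2-yl)deca-1,3-dien-9-yn-7-ol | C#CC[C@@H](O)[C@@H](C(C)C)[C@H](OCc1ccc(OC)cc1)/C=C(C)/C=C | intermediate
16 | (3E,5R,6S,7R)-7-[(tert-butyldimethylsilyl)oxy]-5-[(4-methoxybenzyl)oxy]-3-methyl-6-(propan-2-yl)deca-1,3-dien-9-yne | C#CC[C@@H](O[Si](C)(C)C(C)(C)C)[C@@H](C(C)C)[C@H](OCc1ccc(OC)cc1)/C=C(C)/C=C | intermediate
17 | (E)-alkenyl(dimethyl)alane from 16, dimethylaluminium on C1 and new methyl on C10 (formed in the flask) | C[Al](C)/C=C(C)/C[C@@H](O[Si](C)(C)C(C)(C)C)[C@@H](C(C)C)[C@H](OCc1ccc(OC)cc1)/C=C(C)/C=C | intermediate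
18 | (3E,5R,6S,7R,9E)-7-[(tert-butyldimethylsilyl)oxy]-10-iodo-5-[(4-methoxybenzyl)oxy]-3,9-dimethyl-6-(propan-2-yl)deca-1,3,9-triene | I/C=C(C)/C[C@@H](O[Si](C)(C)C(C)(C)C)[C@@H](C(C)C)[C@H](OCc1ccc(OC)cc1)/C=C(C)/C=C | intermediate
19 | B-alkyl-9-BBN adduct of 18, boron on C2 (formed in the flask) | I/C=C(C)/C[C@@H](O[Si](C)(C)C(C)(C)C)[C@@H](C(C)C)[C@H](OCc1ccc(OC)cc1)/C=C(C)/CCB1C2CCCC1CCC2 | intermediate
20 | (1(10)E,4E,6R,7S,8R)-8-[(tert-butyldimethylsilyl)oxy]-6-[(4-methoxybenzyl)oxy]germacra-1(10),4-diene | [C@@H]1(C(C)C)[C@H](O[Si](C)(C)C(C)(C)C)C/C(C)=C/CC/C(C)=C/[C@H]1OCc2ccc(OC)cc2 | intermediate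
21 | (1(10)E,4E,6R,7S,8R)-8-[(tert-butyldimethylsilyl)oxy]germacra-1(10),4-dien-6-ol | [C@@H]1(C(C)C)[C@H](O[Si](C)(C)C(C)(C)C)C/C(C)=C/CC/C(C)=C/[C@H]1O | intermediate
22 | (1(10)E,4R,5R,6S,7S,8R)-8-[(tert-butyldimethylsilyl)oxy]-4,5-epoxygermacr-1(10)-en-6-ol | O[C@H]1[C@H](C(C)C)[C@H](O[Si](C)(C)C(C)(C)C)C/C(C)=C/CC[C@@]2(C)O[C@H]12 | intermediate
23 | vanillic acid (4-hydroxy-3-methoxybenzoic acid) | COc1cc(C(=O)O)ccc1O | starting material
24 | tert-butyldimethylsilyl 4-[(tert-butyldimethylsilyl)oxy]-3-methoxybenzoate (formed in the flask) | COc1cc(C(=O)O[Si](C)(C)C(C)(C)C)ccc1O[Si](C)(C)C(C)(C)C | intermediate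
25 | 4-[(tert-butyldimethylsilyl)oxy]-3-methoxybenzoic acid | COc1cc(C(=O)O)ccc1O[Si](C)(C)C(C)(C)C | intermediate
26 | mixed anhydride of 25 with 2,4,6-trichlorobenzoic acid (formed in the flask) | COc1cc(C(=O)OC(=O)c2c(Cl)cc(Cl)cc2Cl)ccc1O[Si](C)(C)C(C)(C)C | intermediate
27 | (1(10)E,4R,5R,6S,7S,8R)-8-[(tert-butyldimethylsilyl)oxy]-4,5-epoxygermacr-1(10)-en-6-yl 4-[(tert-butyldimethylsilyl)oxy]-3-methoxybenzoate | COc1cc(C(=O)O[C@H]2[C@H](C(C)C)[C@H](O[Si](C)(C)C(C)(C)C)C/C(C)=C/CC[C@@]3(C)O[C@H]23)ccc1O[Si](C)(C)C(C)(C)C | intermediate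
28 | (1(10)E,4R,5R,6S,7R,8R)-4,5-epoxy-8-hydroxygermacr-1(10)-en-6-yl 4-hydroxy-3-methoxybenzoate | COc1cc(C(=O)O[C@H]2[C@H](C(C)C)[C@H](O)C/C(C)=C/CC[C@@]3(C)O[C@H]23)ccc1O | target

**Step count**

Total: 17 steps. Longest linear sequence: 15 steps (5 → 28 through steps 2–14, 16 and 17).

**Steps most likely to fail**

1. Step 12. Closure of the strained ten-membered ring may be slow. The alkyl(alkenyl)palladium intermediate, or the borate before it, could then be lost to β-hydride elimination, protodeboronation or intermolecular coupling. The fallback sets out from 18 and returns at 20 by an intramolecular Negishi coupling, which needs neither base nor water and uses a preformed, fast-transmetalating organozinc. Hydroboration of 18 with 9-BBN and oxidation with NaBO3·4H2O would give the C2 primary alcohol F1. I2, PPh3 and imidazole would turn it into the C2 primary iodide F2. Zn dust with LiCl in THF inserts into the alkyl C–I bond but not into the alkenyl C–I bond and would give the alkylzinc iodide F3. Slow addition of this to Pd(PPh3)4 in THF at high dilution would form C1–C2 and give 20.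

2. Step 14. Oxygen transfer may proceed through a ring conformer in which O6 lies near the olefin plane (the small O–C–C=C angle that vanadium prefers), which would put the oxygen on the other olefin face.

3. Step 9. Chelation may be incomplete, so that an open, Felkin-type pathway competes and facial selectivity at C8 is poor. The fallback sets out from 13 and returns at 15 and replaces substrate control by reagent control. 13 would be treated at −78 °C with the enantiomer of B-allenyl-diisopinocampheylborane matched to the 8R alcohol (made from propargyl bromide by way of allenylmagnesium bromide and B-methoxy-diisopinocampheylborane), followed by oxidative work-up. The closed six-membered allenylboration transition state takes its facial bias from the terpene ligands. This fallback makes no new compound (F0).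

**Further compounds**

F1 | step 12 | (3E,5R,6S,7R,9E)-7-[(tert-butyldimethylsilyl)oxy]-10-iodo-5-[(4-methoxybenzyl)oxy]-3,9-dimethyl-6-(propan-2-yl)deca-3,9-dien-1-ol (C2 primary alcohol) | I/C=C(C)/C[C@@H](O[Si](C)(C)C(C)(C)C)[C@@H](C(C)C)[C@H](OCc1ccc(OC)cc1)/C=C(C)/CCO
F2 | step 12 | C2 primary iodide derived from F1 (C1 alkenyl iodide retained) | I/C=C(C)/C[C@@H](O[Si](C)(C)C(C)(C)C)[C@@H](C(C)C)[C@H](OCc1ccc(OC)cc1)/C=C(C)/CCI
F3 | step 12 | alkylzinc iodide derived from F2 (zinc on C2) | I/C=C(C)/C[C@@H](O[Si](C)(C)C(C)(C)C)[C@@H](C(C)C)[C@H](OCc1ccc(OC)cc1)/C=C(C)/CC[Zn]I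
F0 | step 9 | none | none
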